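## Retrosynthetic overview

1. The target comes from its C4 acetate, which comes from one bromonium-triggered bicyclisation of an acyclic (6E)-dienyl bromohydrin acetate. Ring A (bromocyclohexane, C5a–C6 bond) closes first, and ring B (oxepane, O1–C9a bond) closes in the same event.
2. The bromohydrin acetate comes from a syn-1,3-diol, made by chelate-controlled 1,2-reduction of a β-hydroxy-α-methylene ketone; the ester goes on the more nucleophilic hydroxyl.
3. The hydroxy enone comes from an allenyl methyl ether and bromoacetaldehyde. The central allene carbon is the donor, and a chiral catalyst sets C2.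
4. Key disconnection, C4–C5: the allenyl ether comes from 1-lithio-1-methoxyallene (a masked acryloyl anion) and geranyl bromide. A carbonyl carbon and an allylic halide carbon, both acceptors, are joined by polarity reversal.
5. All 15 carbons come from methoxyallene (3 C), geranyl bromide (10 C) and (E)-1,4-dibromobut-2-ene (2 C).

Assumption: both antipodes of the two chiral catalysts (steps 3 and 6) are accessible. In step 3 the antipode written is taken to give the drawn configuration; if the sense of induction is the opposite, the mirror-image catalyst is used. In step 6 whichever antipode delivers the drawn configuration is taken. The target is (2R,4R,5aS,7S,9aS) in 1-benzoxepine numbering.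

## Route

Step 1
Reactants: 1 methoxyallene; 2 geranyl bromide
Product: 4 (5E)-3-methoxy-6,10-dimethylundeca-1,2,5,9-tetraene, via 1-lithio-1-methoxyallene 3 (not isolated)
Conditions: n-BuLi, THF, −40 °C; then 2, −78 → 0 °C
Reagents that add atoms: none
Why: Polarity-reversed (acyl anion) alkylation: deprotonated methoxyallene is a masked acryloyl anion, so its O-bearing carbon (the later carbinol carbon C4, by nature an acceptor) displaces bromide from the primary allylic carbon of 2 (also an acceptor) by direct SN2, which leaves the E alkene untouched and creates no stereocentre, and the allenyl ether is kept unhydrolysed so that its unmasking in step 3 forges a second C–C bond.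

Step 2
Reactants: 5 (E)-1,4-dibromobut-2-ene
Product: 7 bromoacetaldehyde, via secondary ozonide 6 (not isolated)
Conditions: O3, CH2Cl2, −78 °C; PPh3, −78 °C → rt; distil
Reagents that add atoms: ozone [O-][O+]=O
Why: Ozonolysis with reductive work-up cleaves the symmetrical alkene into two molecules of anhydrous, monomeric aldehyde, and no stereocentre is formed.

Step 3
Reactants: 4 (5E)-3-methoxy-6,10-dimethylundeca-1,2,5,9-tetraene; 7 bromoacetaldehyde
Product: 9 (2R,6E)-1-bromo-2-hydroxy-7,11-dimethyl-3-methylidenedodeca-6,10-dien-4-one, via dienol ether ene adduct 8 (not isolated)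
Conditions: 7 (1.5 equiv), Ti(OiPr)4 (10 mol %), (R)-2-[(3-bromo-5-tert-butyl-2-hydroxybenzylidene)amino]-1,1'-binaphthyl-2'-ol (20 mol %), 2,6-di-tert-butyl-4-methylpyridine (0.4 equiv), toluene, 0 °C; then oxalic acid (cat.), THF–H2O, 0 °C
Reagents that add atoms: water O
Why: Proposed new method: the tetravalent-titanium Schiff-base complex binds the very electrophilic aldehyde 7 and exposes its Re face, the enol-ether π bond of 4 attacks through the central allene carbon while the doubly allylic C4–H passes to the aldehyde oxygen (ene/aldol-type turnover) to give 8, and kinetic α-protonation with hydrolysis then releases the α-methylene ketone without moving the 6E alkene, so the catalyst sets the 2R carbinol centre; the closest known reaction types are the titanium-catalysed enantioselective ene-type aldol addition of 2-methoxypropene to aldehydes and the Lewis-acid-catalysed enantioselective α-acylvinyl addition of silyloxyallenes to aldehydes.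

Step 4
Reactants: 9 (2R,6E)-1-bromo-2-hydroxy-7,11-dimethyl-3-methylidenedodeca-6,10-dien-4-one
Product: 11 (2R,4R,6E)-1-bromo-7,11-dimethyl-3-methylidenedodeca-6,10-diene-2,4-diol, via diethylboron chelate 10 (not isolated)
Conditions: Et2BOMe, THF–MeOH 4:1, −78 °C; NaBH4, −78 °C; repeated evaporation from MeOH
Reagents that add atoms: none
Why: Narasaka–Prasad reduction: boron locks the β-hydroxy ketone in a six-membered chelate that activates the carbonyl for 1,2-attack, and external hydride adds axially to give the 2,4-syn diol, so the 2R centre sets the new 4R centre while the cold, non-oxidative work-up spares the bromohydrin.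

Step 5
Reactants: 11 (2R,4R,6E)-1-bromo-7,11-dimethyl-3-methylidenedodeca-6,10-diene-2,4-diol
Product: 12 (2R,4R,6E)-1-bromo-2-hydroxy-7,11-dimethyl-3-methylidenedodeca-6,10-dien-4-yl acetate
Conditions: Ac2O (1.05 equiv), 2,4,6-collidine, 4-(dimethylamino)pyridine (5 mol %), CH2Cl2, −40 °C
Reagents that add atoms: acetic anhydride CC(=O)OC(C)=O
Why: Site-selective acylation: the vicinal C–Br bond deactivates the C2 hydroxyl inductively, so C4–OH reacts first, any 2-O-acetate drifts by 1,3-acyl shift to the ester of the less acidic alcohol, and no stereocentre is touched.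

Step 6
Reactants: 12 (2R,4R,6E)-1-bromo-2-hydroxy-7,11-dimethyl-3-methylidenedodeca-6,10-dien-4-yl acetate
Product: 13 (2R,4R,5aS,7S,9aS)-7-bromo-2-(bromomethyl)-6,6,9a-trimethyl-3-methylidenedecahydro-1-benzoxepin-4-yl acetate
Conditions: 1,3-dibromo-5,5-dimethylhydantoin (0.55 equiv), 3,3'-bis(2,4,6-triisopropylphenyl)-1,1'-binaphthyl-2,2'-diyl N-(trifluoromethylsulfonyl)thiophosphoramide (10 mol %, the antipode that leads to the 7S product), toluene–CH2Cl2 1:1, −78 °C
Reagents that add atoms: 1,3-dibromo-5,5-dimethylhydantoin CC1(C)C(=O)N(Br)C(=O)N1Br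
Why: Proposed new method: Lewis-base-catalysed enantioselective bromonium-induced polyene cyclisation extended to a hydroxyl terminator, in which the chiral P=S/N–H catalyst passes Br+ to one face of the electron-rich terminal alkene (sets 7S), the 6E alkene adds in a chair-like anti fashion (sets 5aS, Br equatorial) and the C2 hydroxyl traps the tertiary cation anti to the new C–C bond (sets 9aS, trans fusion), while the ester oxygen at C4 cannot close the otherwise favoured five-membered ether and the 1,1-disubstituted alkene is deactivated by two allylic C–O bonds; the closest known reaction types are the biomimetic hydroxyl-terminated bromocyclisation to the bromo-oxepane core of this sesquiterpene family and the catalytic asymmetric bromocyclisation of geranylarenes and geranylphenols, and a wrong fold gives a separable diastereomer, not the enantiomer.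

Step 7
Reactants: 13 (2R,4R,5aS,7S,9aS)-7-bromo-2-(bromomethyl)-6,6,9a-trimethyl-3-methylidenedecahydro-1-benzoxepin-4-yl acetate
Product: 14 (2R,4R,5aS,7S,9aS)-7-bromo-2-(bromomethyl)-6,6,9a-trimethyl-3-methylidenedecahydro-1-benzoxepin-4-ol
Conditions: K2CO3 (0.2 equiv), MeOH, 0 °C
Reagents that add atoms: none
Why: Base-catalysed transesterification cleaves only the acyl–O bond, so 4R is retained; the equatorial neopentyl-type secondary bromide has no antiperiplanar hydrogen, and the C4 alkoxide sits trans to the CH2Br group, so neither bromide is lost.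

## Compound list

1 | methoxyallene (1-methoxypropa-1,2-diene) | C=C=COC | starting material
2 | geranyl bromide, (2E)-1-bromo-3,7-dimethylocta-2,6-diene | CC(C)=CCC/C(C)=C/CBr | starting material
3 | 1-lithio-1-methoxyallene | [Li]C(OC)=C=C | intermediate
4 | (5E)-3-methoxy-6,10-dimethylundeca-1,2,5,9-tetraene | C=C=C(OC)C/C=C(\C)CCC=C(C)C | intermediate
5 | (E)-1,4-dibromobut-2-ene | BrC/C=C/CBr | starting material
6 | 3,5-bis(bromomethyl)-1,2,4-trioxolane (secondary ozonide, cis/trans mixture) | BrCC1OOC(CBr)O1 | intermediate
7 | bromoacetaldehyde | O=CCBr | intermediate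
8 | (2R,4Z,6E)-1-bromo-4-methoxy-7,11-dimethyl-3-methylidenedodeca-4,6,10-trien-2-ol | O[C@@H](CBr)C(=C)/C(OC)=C/C=C(\C)CCC=C(C)C | intermediate
9 | (2R,6E)-1-bromo-2-hydroxy-7,11-dimethyl-3-methylidenedodeca-6,10-dien-4-one | O[C@@H](CBr)C(=C)C(=O)C/C=C(\C)CCC=C(C)C | intermediate
10 | (2R,6E)-1-bromo-7,11-dimethyl-3-methylidene-4-oxododeca-6,10-dien-2-yl diethylborinate (boron chelate) | CCB(CC)O[C@@H](CBr)C(=C)C(=O)C/C=C(\C)CCC=C(C)C | intermediate
11 | (2R,4R,6E)-1-bromo-7,11-dimethyl-3-methylidenedodeca-6,10-diene-2,4-diol (syn diol) | O[C@@H](CBr)C(=C)[C@H](O)C/C=C(\C)CCC=C(C)C | intermediate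
12 | (2R,4R,6E)-1-bromo-2-hydroxy-7,11-dimethyl-3-methylidenedodeca-6,10-dien-4-yl acetate | O[C@@H](CBr)C(=C)[C@H](OC(C)=O)C/C=C(\C)CCC=C(C)C | intermediate
13 | (2R,4R,5aS,7S,9aS)-7-bromo-2-(bromomethyl)-6,6,9a-trimethyl-3-methylidenedecahydro-1-benzoxepin-4-yl acetate | C=C1[C@H](OC(C)=O)C[C@H]2C(C)(C)[C@@H](Br)CC[C@]2(C)O[C@H]1CBr | intermediate
14 | (2R,4R,5aS,7S,9aS)-7-bromo-2-(bromomethyl)-6,6,9a-trimethyl-3-methylidenedecahydro-1-benzoxepin-4-ol | C=C1[C@H](O)C[C@H]2C(C)(C)[C@@H](Br)CC[C@]2(C)O[C@H]1CBr | target

## Step count and risks

Total steps: 7. Longest linear sequence: 6 (steps 1, 3, 4, 5, 6, 7).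

**Most likely to fail, first: step 6.**
- A weakly nucleophilic, β-bromo-substituted hydroxyl must close a seven-membered ring on a tertiary cation before proton loss.
- The required fold places the CH2Br group syn to the angular methyl, so the substrate bias may oppose the catalyst.
- The fallback sets out from 12 and replaces the bromonium by a mercuronium trigger in two stages.
- Hg(OTf)2 complexed by C2-symmetric 2,2'-(propane-2,2-diyl)bis(4-tert-butyl-4,5-dihydrooxazole) of the required handedness in CH2Cl2 at −78 °C starts the same chair-like bicyclisation. The divalent-mercury adduct forms reversibly, which gives ring B time to close.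
- Aqueous KBr then gives [(2R,4R,5aS,7S,9aS)-4-acetoxy-2-(bromomethyl)-6,6,9a-trimethyl-3-methylidenedecahydro-1-benzoxepin-7-yl]mercury bromide F1, which can be freed of its diastereomer by crystallisation.
- Br2, LiBr and pyridine exchange C–Hg for the equatorial C–Br bond, and the route is rejoined at 13.

**Second: step 3.**
- An allenyl ether has not been used in this catalytic ene-type aldol.
- The turnover, the enantioselectivity and the kinetic hydrolysis are all untested.
- The fallback sets out from 4 and 7 and moves the source of absolute configuration from C2 to C4.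
- BF3·OEt2 (cat.) in CH2Cl2 at −78 °C followed by aqueous work-up gives racemic (6E)-1-bromo-2-hydroxy-7,11-dimethyl-3-methylidenedodeca-6,10-dien-4-one F2.
- Reagent-controlled reduction with (S)-1-methyl-3,3-diphenyltetrahydro-3H-pyrrolo[1,2-c][1,3,2]oxazaborole and BH3·SMe2 treats the branched vinyl group as the large substituent and makes every molecule 4R.
- The product is a 1:1 pair of diastereomers: the anti isomer (2S,4R,6E)-1-bromo-7,11-dimethyl-3-methylidenedodeca-6,10-diene-2,4-diol F3, which is removed by chromatography, and the syn isomer.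
- The syn isomer is 11, where the route is rejoined.

**Third: step 5.**
- The two secondary allylic hydroxyls differ mainly in electronics, so mixtures of mono- and diacetates are possible.
- The fallback sets out from 11 and removes the competition instead of relying on it.
- K2CO3 in MeOH at 0 °C closes the bromohydrin to (3R,5E)-6,10-dimethyl-2-[(2R)-oxiran-2-yl]undeca-1,5,9-trien-3-ol F4.
- Ac2O and pyridine acetylate the single remaining hydroxyl of F4 to give (3R,5E)-6,10-dimethyl-2-[(2R)-oxiran-2-yl]undeca-1,5,9-trien-3-yl acetate F5.
- Li2NiBr4 in THF opens the oxirane at its terminal carbon with retention at the carbinol centre, and the route is rejoined at 12.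

## Further compounds

F1 | step 6 | [(2R,4R,5aS,7S,9aS)-4-acetoxy-2-(bromomethyl)-6,6,9a-trimethyl-3-methylidenedecahydro-1-benzoxepin-7-yl]mercury bromide | C=C1[C@H](OC(C)=O)C[C@H]2C(C)(C)[C@@H]([Hg]Br)CC[C@]2(C)O[C@H]1CBr
F2 | step 3 | racemic (6E)-1-bromo-2-hydroxy-7,11-dimethyl-3-methylidenedodeca-6,10-dien-4-one | OC(CBr)C(=C)C(=O)C/C=C(\C)CCC=C(C)C
F3 | step 3 | (2S,4R,6E)-1-bromo-7,11-dimethyl-3-methylidenedodeca-6,10-diene-2,4-diol | O[C@H](CBr)C(=C)[C@H](O)C/C=C(\C)CCC=C(C)C
F4 | step 5 | (3R,5E)-6,10-dimethyl-2-[(2R)-oxiran-2-yl]undeca-1,5,9-trien-3-ol | C1O[C@@H]1C(=C)[C@H](O)C/C=C(\C)CCC=C(C)C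
F5 | step 5 | (3R,5E)-6,10-dimethyl-2-[(2R)-oxiran-2-yl]undeca-1,5,9-trien-3-yl acetate | C1O[C@@H]1C(=C)[C@H](OC(C)=O)C/C=C(\C)CCC=C(C)C
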